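The route cuts the C2–C3 bond of the dihydrofuran ring. C2 is an ether methine (O1–C2–H) lying 1,5 to the benzylic C3 across O1–C7a–C3a. C3 is therefore carried as an aldehyde-derived cobalt carbene radical that abstracts one of the two enantiotopic C2 hydrogens of an achiral aryl 2-hydroxy-2-methylpropyl ether, then closes the ring by C–C bond formation, setting C2 under catalyst control. The precursor is a flat benzaldehyde tosylhydrazone built from resacetophenone and isobutylene oxide. A catalytic asymmetric Mukaiyama aldol with 2,2-dimethylchromane-6-carbaldehyde then adds the carbinol arm and its stereocentre.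

Key step: step 6

Remark: the target is read as the (3S)-carbinol, (2S)-dihydrobenzofuran isomer; 2,2-dimethylchromane-6-carbaldehyde is taken to be a catalogue aldehyde; in both catalyst-controlled steps the antipode used is the one expected to give the required sense, to be confirmed on the first run (MTPA ester analysis), the mirror-image catalysts being equally accessible.

Step 1
Reactants: 1 1-(2,4-dihydroxyphenyl)ethan-1-one (resacetophenone); 2 2,2-dimethyloxirane
Product: 3 1-[2-hydroxy-4-(2-hydroxy-2-methylpropoxy)phenyl]ethan-1-one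
Conditions: K2CO3 (0.5 equiv), DMF, 90 °C, sealed tube
Reagents that add atoms: none
Why: The 4-OH is the free, more acidic phenol (the 2-OH is hydrogen-bonded to the acetyl group), and its phenoxide should open the epoxide at the unhindered CH2 terminus (SN2 epoxide opening, Williamson-type O-alkylation).

Step 2
Reactants: 3 1-[2-hydroxy-4-(2-hydroxy-2-methylpropoxy)phenyl]ethan-1-one
Product: 4 1-[5-bromo-2-hydroxy-4-(2-hydroxy-2-methylpropoxy)phenyl]ethan-1-one
Conditions: NBS (1.0 equiv), MeCN, 0 °C to rt
Reagents that add atoms: N-bromosuccinimide, O=C1CCC(=O)N1Br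
Why: Electrophilic aromatic bromination should go to C5, which is para to the free phenol, ortho to the alkoxy group and less hindered than C3 between the two oxygens.

Step 3
Reactants: 4 1-[5-bromo-2-hydroxy-4-(2-hydroxy-2-methylpropoxy)phenyl]ethan-1-one
Product: 5 1-[5-bromo-4-(2-hydroxy-2-methylpropoxy)-2-{[tri(propan-2-yl)silyl]oxy}phenyl]ethan-1-one
Conditions: TIPSOTf (1.1 equiv), 2,6-lutidine, CH2Cl2, 0 °C
Reagents that add atoms: triisopropylsilyl trifluoromethanesulfonate, CC(C)[Si](C(C)C)(C(C)C)OS(=O)(=O)C(F)(F)F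
Why: O-Silylation of the phenol; the tertiary alcohol is too hindered for the triisopropylsilyl group under these conditions and the weak pyridine base should not enolise the ketone.

Step 4
Reactants: 5 1-[5-bromo-4-(2-hydroxy-2-methylpropoxy)-2-{[tri(propan-2-yl)silyl]oxy}phenyl]ethan-1-one
Product: 6 5-acetyl-2-(2-hydroxy-2-methylpropoxy)-4-{[tri(propan-2-yl)silyl]oxy}benzaldehyde
Conditions: Pd(OAc)2 (1 mol %), di(1-adamantyl)-n-butylphosphine (3 mol %), CO/H2 (1:1, 5 bar), TMEDA, toluene, 100 °C
Reagents that add atoms: carbon monoxide, [C-]#[O+]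
Why: Palladium-catalysed reductive carbonylation (formylation) of the aryl bromide by oxidative addition, CO insertion and hydrogenolysis of the acyl-palladium species, which is expected to outpace capture by the hindered tertiary alcohol.

Step 5
Reactants: 6 5-acetyl-2-(2-hydroxy-2-methylpropoxy)-4-{[tri(propan-2-yl)silyl]oxy}benzaldehyde
Product: 7 N'-[(E)-(5-acetyl-2-(2-hydroxy-2-methylpropoxy)-4-{[tri(propan-2-yl)silyl]oxy}phenyl)methylidene]-4-methylbenzenesulfonohydrazide
Conditions: TsNHNH2 (1.05 equiv), MeOH, rt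
Reagents that add atoms: 4-methylbenzenesulfonohydrazide, Cc1ccc(cc1)S(=O)(=O)NN
Why: Hydrazone condensation should be selective for the aldehyde, which is far more electrophilic than the conjugated, ortho-silyloxy-shielded methyl ketone.

Step 6
Reactants: 7 N'-[(E)-(5-acetyl-2-(2-hydroxy-2-methylpropoxy)-4-{[tri(propan-2-yl)silyl]oxy}phenyl)methylidene]-4-methylbenzenesulfonohydrazide
Product: 9 1-[(2S)-2-(2-hydroxypropan-2-yl)-6-{[tri(propan-2-yl)silyl]oxy}-2,3-dihydro-1-benzofuran-5-yl]ethan-1-one, via aryldiazomethane 8 (not isolated)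
Conditions: cobalt(II) complex of a D2-symmetric chiral amidoporphyrin (four 2,2-dimethylcyclopropanecarboxamide units, 3,5-di-tert-butylphenyl meso groups; 2 mol %), Cs2CO3 (2 equiv), toluene, 40 °C, N2
Reagents that add atoms: none
Why: Base-induced loss of sulfinate from 7 (Bamford–Stevens) should give the aryldiazomethane 8, which the Co(II) metalloradical converts, with loss of N2, into an α-Co(III)-benzyl (carbene) radical at C3; this abstracts a hydrogen atom from the O–CH2 group through a six-membered transition state (1,5-HAT), and the resulting α-aryloxyalkyl radical at C2 attacks C3 with homolytic displacement of Co(II), forming the C2–C3 bond. The closest known reaction type is the Co(II)-metalloradical enantioselective intramolecular C–H alkylation with aryldiazomethanes generated in situ from aldehyde tosylhydrazones, the radical counterpart of the 1,5-C–H insertion by which o-alkoxyaryl carbenes give 2,3-dihydrobenzofurans. The dihydrofuran ring closes by a 5-exo-tet radical substitution at the Co–C3 bond. The C2 stereocentre is set by the chiral hydrogen-bonding cavity of the porphyrin, which selects one of the two enantiotopic C2–H atoms and holds the short-lived C2 radical for closure on the same face; the catalyst antipode giving (2S) is used. The step needs 1,5-HAT to outrun carbene dimerisation (azine or stilbene) and O–H insertion: the O–CH2 hydrogens are the only weak C–H bonds within reach (the CMe2 carbon carries none, the acetyl and silyl groups are remote), the diazo compound is released slowly from the sparingly soluble salt, and the radical pathway disfavours O–H insertion at the tertiary alcohol.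

Step 7
Reactants: 9 1-[(2S)-2-(2-hydroxypropan-2-yl)-6-{[tri(propan-2-yl)silyl]oxy}-2,3-dihydro-1-benzofuran-5-yl]ethan-1-one
Product: 10 tri(propan-2-yl){[(2S)-2-{2-[(trimethylsilyl)oxy]propan-2-yl}-5-{1-[(trimethylsilyl)oxy]ethenyl}-2,3-dihydro-1-benzofuran-6-yl]oxy}silane
Conditions: TMSOTf (2.5 equiv), Et3N (3 equiv), CH2Cl2, 0 °C
Reagents that add atoms: trimethylsilyl trifluoromethanesulfonate, C[Si](C)(C)OS(=O)(=O)C(F)(F)F
Why: Soft enolisation (silyl triflate/amine) should give the only possible, terminal enol silane of the methyl ketone and silylate the tertiary alcohol in the same operation, leaving the non-enolisable C2 stereocentre untouched.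

Step 8
Reactants: 10 tri(propan-2-yl){[(2S)-2-{2-[(trimethylsilyl)oxy]propan-2-yl}-5-{1-[(trimethylsilyl)oxy]ethenyl}-2,3-dihydro-1-benzofuran-6-yl]oxy}silane; 11 2,2-dimethyl-3,4-dihydro-2H-chromene-6-carbaldehyde
Product: 14 (3S)-3-(2,2-dimethyl-3,4-dihydro-2H-chromen-6-yl)-3-hydroxy-1-[(2S)-6-hydroxy-2-(2-hydroxypropan-2-yl)-2,3-dihydro-1-benzofuran-5-yl]propan-1-one, via trichlorosilyl aldolate 12 (not isolated), via bis-silyl aldol 13 (not isolated)
Conditions: SiCl4 (1.5 equiv), (S,S)-bisphosphoramide from N,N'-dimethyl-1,1'-binaphthyl-2,2'-diamine (pentamethylene-linked, 5 mol %), i-Pr2NEt (10 mol %), CH2Cl2, −78 °C; cold aq. KF/NaHCO3; crude, TBAF/AcOH (1:1), THF, 0 °C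
Reagents that add atoms: none
Why: In this Lewis-base-activated SiCl4 Mukaiyama aldol the chiral phosphoramide-bound trichlorosilyl cation should activate 11 and expose its Si face to the enol silane in an open transition state, setting the (3S)-carbinol under catalyst control independently of the remote C2 centre, and the buffered fluoride should then remove the aryl TIPS and tertiary TMS ethers without a base strong enough for retro-aldol or elimination.

Compound list
1 | 1-(2,4-dihydroxyphenyl)ethan-1-one (resacetophenone) | CC(=O)c1ccc(O)cc1O | starting material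
2 | 2,2-dimethyloxirane (isobutylene oxide) | CC1(C)CO1 | starting material
3 | 1-[2-hydroxy-4-(2-hydroxy-2-methylpropoxy)phenyl]ethan-1-one | CC(=O)c1ccc(OCC(C)(C)O)cc1O | intermediate
4 | 1-[5-bromo-2-hydroxy-4-(2-hydroxy-2-methylpropoxy)phenyl]ethan-1-one | CC(=O)c1cc(Br)c(OCC(C)(C)O)cc1O | intermediate
5 | 1-[5-bromo-4-(2-hydroxy-2-methylpropoxy)-2-{[tri(propan-2-yl)silyl]oxy}phenyl]ethan-1-one | CC(=O)c1cc(Br)c(OCC(C)(C)O)cc1O[Si](C(C)C)(C(C)C)C(C)C | intermediate
6 | 5-acetyl-2-(2-hydroxy-2-methylpropoxy)-4-{[tri(propan-2-yl)silyl]oxy}benzaldehyde | CC(=O)c1cc(C=O)c(OCC(C)(C)O)cc1O[Si](C(C)C)(C(C)C)C(C)C | intermediate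
7 | N'-[(E)-(5-acetyl-2-(2-hydroxy-2-methylpropoxy)-4-{[tri(propan-2-yl)silyl]oxy}phenyl)methylidene]-4-methylbenzenesulfonohydrazide | CC(=O)c1cc(/C=N/NS(=O)(=O)c2ccc(C)cc2)c(OCC(C)(C)O)cc1O[Si](C(C)C)(C(C)C)C(C)C | intermediate
8 | 1-[5-(diazomethyl)-4-(2-hydroxy-2-methylpropoxy)-2-{[tri(propan-2-yl)silyl]oxy}phenyl]ethan-1-one | CC(=O)c1cc(C=[N+]=[N-])c(OCC(C)(C)O)cc1O[Si](C(C)C)(C(C)C)C(C)C | intermediate
9 | 1-[(2S)-2-(2-hydroxypropan-2-yl)-6-{[tri(propan-2-yl)silyl]oxy}-2,3-dihydro-1-benzofuran-5-yl]ethan-1-one | CC(=O)c1cc2c(cc1O[Si](C(C)C)(C(C)C)C(C)C)O[C@H](C(C)(C)O)C2 | intermediate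
10 | tri(propan-2-yl){[(2S)-2-{2-[(trimethylsilyl)oxy]propan-2-yl}-5-{1-[(trimethylsilyl)oxy]ethenyl}-2,3-dihydro-1-benzofuran-6-yl]oxy}silane | C=C(O[Si](C)(C)C)c1cc2c(cc1O[Si](C(C)C)(C(C)C)C(C)C)O[C@H](C(C)(C)O[Si](C)(C)C)C2 | intermediate
11 | 2,2-dimethyl-3,4-dihydro-2H-chromene-6-carbaldehyde | CC1(C)CCc2cc(C=O)ccc2O1 | starting material
12 | (3S)-3-(2,2-dimethyl-3,4-dihydro-2H-chromen-6-yl)-3-[(trichlorosilyl)oxy]-1-[(2S)-6-{[tri(propan-2-yl)silyl]oxy}-2-{2-[(trimethylsilyl)oxy]propan-2-yl}-2,3-dihydro-1-benzofuran-5-yl]propan-1-one | CC1(C)CCc2cc([C@@H](O[Si](Cl)(Cl)Cl)CC(=O)c3cc4c(cc3O[Si](C(C)C)(C(C)C)C(C)C)O[C@H](C(C)(C)O[Si](C)(C)C)C4)ccc2O1 | intermediate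
13 | (3S)-3-(2,2-dimethyl-3,4-dihydro-2H-chromen-6-yl)-3-hydroxy-1-[(2S)-6-{[tri(propan-2-yl)silyl]oxy}-2-{2-[(trimethylsilyl)oxy]propan-2-yl}-2,3-dihydro-1-benzofuran-5-yl]propan-1-one | CC1(C)CCc2cc([C@@H](O)CC(=O)c3cc4c(cc3O[Si](C(C)C)(C(C)C)C(C)C)O[C@H](C(C)(C)O[Si](C)(C)C)C4)ccc2O1 | intermediate
14 | (3S)-3-(2,2-dimethyl-3,4-dihydro-2H-chromen-6-yl)-3-hydroxy-1-[(2S)-6-hydroxy-2-(2-hydroxypropan-2-yl)-2,3-dihydro-1-benzofuran-5-yl]propan-1-one | CC1(C)CCc2cc([C@@H](O)CC(=O)c3cc4c(cc3O)O[C@H](C(C)(C)O)C4)ccc2O1 | target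

Total step count: 8. Longest linear sequence: 8 steps (1 to 14); aldehyde 11 enters in the last step.

Steps most likely to fail

Step 6. The hydrogen-atom abstraction at this neopentyl-type O–CH2 site may discriminate poorly between the two enantiotopic C2–H atoms, so that the enantiomeric purity at C2 is eroded. The fallback sets out from 7 and separates ring closure from stereocontrol. The same C2–C3 closure is run with achiral cobalt(II) tetraphenylporphyrin (Cs2CO3, toluene, 60 °C) to give racemic 1-[2-(2-hydroxypropan-2-yl)-6-{[tri(propan-2-yl)silyl]oxy}-2,3-dihydro-1-benzofuran-5-yl]ethan-1-one F1. Its enantiomers are separated by preparative supercritical-fluid chromatography on a polysaccharide chiral stationary phase, and the (2S)-enantiomer is 9, where the route is rejoined. The stereocentre is then secured by resolution instead of catalyst control.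

Step 8. The electron-rich benzylic trichlorosilyl aldolate may ionise and eliminate to the chalcone, facial selectivity with the hindered enol silane may be poor, or retro-aldol cleavage may set in during desilylation. The fallback sets out from 9, omits the enol silane and the silicon Lewis acid, and uses a reagent-controlled boron aldol through a closed six-membered transition state. Ketone 9 is enolised with B-chlorodiisopinocampheylborane (antipode chosen for Si-face attack; 2.2 equiv, the extra equivalent masking the tertiary alcohol as a borinate) and Et3N in Et2O at 0 °C, and 11 is added at −78 °C. Buffered oxidative work-up (H2O2, pH 7, MeOH) should give (3S)-3-(2,2-dimethyl-3,4-dihydro-2H-chromen-6-yl)-3-hydroxy-1-[(2S)-2-(2-hydroxypropan-2-yl)-6-{[tri(propan-2-yl)silyl]oxy}-2,3-dihydro-1-benzofuran-5-yl]propan-1-one F3. Treatment with TBAF/AcOH in THF at 0 °C then removes the aryl silyl ether and returns to the route at 14.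

Step 4. The acyl-palladium intermediate may be intercepted by the tertiary hydroxyl group (lactone formation), or the aryl-palladium species may be reduced before CO insertion (hydrodebromination). The fallback sets out from 5 and brings in the formyl carbon as a vinyl group instead of through CO. Stille coupling with tributyl(vinyl)stannane (Pd(PPh3)4, toluene, 100 °C) should give 1-[5-ethenyl-4-(2-hydroxy-2-methylpropoxy)-2-{[tri(propan-2-yl)silyl]oxy}phenyl]ethan-1-one F2. Lemieux–Johnson cleavage (OsO4 cat., NaIO4, 2,6-lutidine, dioxane–water) of the vinyl group then returns to the route at 6.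

Further compounds
F1 | step 6 | racemic 1-[2-(2-hydroxypropan-2-yl)-6-{[tri(propan-2-yl)silyl]oxy}-2,3-dihydro-1-benzofuran-5-yl]ethan-1-one | CC(=O)c1cc2c(cc1O[Si](C(C)C)(C(C)C)C(C)C)OC(C(C)(C)O)C2
F2 | step 4 | 1-[5-ethenyl-4-(2-hydroxy-2-methylpropoxy)-2-{[tri(propan-2-yl)silyl]oxy}phenyl]ethan-1-one | CC(=O)c1cc(C=C)c(OCC(C)(C)O)cc1O[Si](C(C)C)(C(C)C)C(C)C
F3 | step 8 | (3S)-3-(2,2-dimethyl-3,4-dihydro-2H-chromen-6-yl)-3-hydroxy-1-[(2S)-2-(2-hydroxypropan-2-yl)-6-{[tri(propan-2-yl)silyl]oxy}-2,3-dihydro-1-benzofuran-5-yl]propan-1-one | CC1(C)CCc2cc([C@@H](O)CC(=O)c3cc4c(cc3O[Si](C(C)C)(C(C)C)C(C)C)O[C@H](C(C)(C)O)C4)ccc2O1
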